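We begin with an easy subtraction. The north-east run is this very flask followed so far, and its starting material lost 9 percentage points in the first 1.00 min but 4 points between 8.00 min and 12.0 min. By that last reading about a third has gone, so we watch for a stall. Each round of the catalyst takes one starting material and one second substrate, which gives the turnover number n, and from it the cover Ω, the second substrate that those turnovers can work through over the second substrate charged:

n = 32.0% × 18 mM / 0.14 µM = 41100

Ω = n × 0.14 µM / 14.4 mM = 0.400

The zero of this scale is Ω = 1, where catalyst and second substrate give out together. Here Ω is lower than that, so we expect the catalyst to stop first, with 60.0% of the second substrate still free. We then expect no gain above 2 points from dawn or autumn, while spring, if the fresh catalyst repeats n, lifts Ω to 0.800.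

One number is not enough. The north run, hotter and charged with more starting material, gives n = 28900 at its last reading, 4.00 min, lower than ours, but that reading comes earlier than ours, so we do not carry n over between those settings. Ω also counts starting material used, not target. Target reads 20.0% on average over the last two readings, which as a share of the starting material used is s = 0.625. If a second burst equals the first and the split returns after removal, we reckon:

now: 20.0%

spring: 40.0%

summer: 26.7%

| setting | north-east | north | flask |
|---|---|---|---|
| starting material | 18 mM | 27 mM | 18 mM |
| second substrate | 14.4 mM | 14.4 mM | 14.4 mM |
| free enzyme | 0.14 µM | 0.14 µM | 0.14 µM |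
| temperature | 37 °C | 43 °C | 37 °C |
| remark | the very flask that is asked about, followed so far | run made earlier |  |
| time |  |  | 20 min |

| run | time / min | target / % | starting material / % |
|---|---|---|---|
| north-east | 1.00 | 8 | 91 |
| north-east | 3.00 | 16 | 81 |
| north-east | 6.00 | 21 | 73 |
| north-east | 8.00 | 21 | 72 |
| north-east | 12.0 | 19 | 68 |
| north | 0.833 | 7 | 91 |
| north | 1.50 | 8 | 91 |
| north | 2.50 | 9 | 90 |
| north | 3.00 | 10 | 89 |
| north | 4.00 | 9 | 85 |

(scatter of a reading: 1.5 percentage points)

- autumn: at 20 min add second substrate, 100% of the amount charged, then wait 20 min
- spring: at 20 min add free enzyme, 100% of the amount charged, then wait 20 min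
- dawn: change nothing and wait 20 min more
- summer: at 20 min take out 90% of the target then present, then wait 20 min

- percentages count the starting material that a species holds: one spent catalyst A counts as two
- what is taken out of target is counted as made
- steps under discussion: free enzyme -> unfolded enzyme; starting material + free enzyme <-> first complex; first complex -> loaded enzyme + first product; second substrate + loaded enzyme <-> second complex; second complex -> free enzyme + target; 2 second complex -> spent catalyst A; free enzyme -> spent catalyst B; target <-> isomer of the product
- additions bring no volume worth counting

1. target, in percent of the starting material first charged, at 20 min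
2. the option that brings most further target ("none" if no option brings more than 2 percentage points) (autumn / spring / dawn / summer / none)
3. target present, with what was taken out counted in, in percent of the starting material first charged, after spring
4. target present, with what was taken out counted in, in percent of the starting material first charged, after summer

The forecast also holds that “the catalyst is dying” and picks spring, as we do, but its numbers are lower than ours: 14% now, 20% after spring, 16% after summer.

The flask gives 20.7%, and spring is best, with 14 points further target, 34.9% in the count, against 27.4% after summer. At 20.0 min it holds 60% of its second substrate and 0.123% of the catalyst as free enzyme.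

    free enzyme → unfolded enzyme (k = 4.60 × 10⁻⁴ /s, Ea = 233 kJ/mol)
    starting material + free enzyme ⇌ first complex (K = 39.0 /M, k = 3.80 × 10⁵ /M/s, Ea = 15.0 kJ/mol, ΔH = −59.0 kJ/mol)
    first complex → loaded enzyme + first product (k = 1400 /s, Ea = 49.0 kJ/mol)
    second substrate + loaded enzyme ⇌ second complex (K = 24.0 /M, k = 7.10 × 10⁶ /M/s, Ea = 13.0 kJ/mol, ΔH = 8.00 kJ/mol)
    second complex → free enzyme + target (k = 1500 /s, Ea = 59.0 kJ/mol)
    2 second complex → spent catalyst A (k = 73000 /M/s, Ea = 18.0 kJ/mol)
    free enzyme → spent catalyst B (k = 0.0160 /s, Ea = 88.0 kJ/mol)
    target ⇌ isomer of the product (K = 0.560, k = 0.00360 /s, Ea = 90.0 kJ/mol, ΔH = 21.0 kJ/mol)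
    (constants at 37 °C)

The neighbour charged with 5.6 × 10⁻⁴ mM of free enzyme has, at our n, Ω = 1.60, above the zero of the scale, so we take second substrate as the limiting reagent and reckon s × 14.4 mM / 18 mM = 50.0% target. That neighbour ends with 4.8% of its second substrate and 48.9% target.

The readings are simulated from invented constants, noise included.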